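**Retrosynthetic overview**

1. Target 21 comes from its penta-benzyl ether 20, and 20 from 18, in which C4 is still CH–NO2. The ketone is unveiled last, so no flavone or 3-aroylbenzofuran can form while the ketal is built.
2. 18 comes from flavan phenol 9 and β-nitroenone 16. The key C3–C8′ bond is a catalyst-controlled Friedel–Crafts addition of the phenol to the nitroalkene, which acts as an enolonium equivalent of the ring A ketone.
3. The resulting keto diphenol closes the dihydrofuran and pyran rings together as one cis-fused ketal; the ketal configuration follows C3.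
4. 16 comes from aryl nitromethane 13 and arylglyoxal 14 (Henry reaction, dehydration); 9 comes from enone 5 by asymmetric transfer hydrogenation and Mitsunobu closure.
5. Ring order: flavan pyran ring (step 5), then both ketal rings (step 12), then the C4 ketone (step 13).

Assumption: the SMILES is read literally (flavan C2′ R, ketal C2 S, ring-fusion C3 S; flavanone-type unit unprimed, flavan unit primed), and 1 and 4 are bought.

**Route**

Step 1
Reactants: 1 2,4,6-trihydroxybenzaldehyde
Product: 2 2,6-dihydroxy-4-(methoxymethoxy)benzaldehyde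
Conditions: MOMCl (1.05 equiv), iPr2NEt, CH2Cl2, 0 °C
Reagents that add atoms: chloromethyl methyl ether, COCCl
Why: Williamson-type O-alkylation; the 4-OH is the most acidic and the only one not hydrogen-bonded to the aldehyde, so it reacts first.

Step 2
Reactants: 2 2,6-dihydroxy-4-(methoxymethoxy)benzaldehyde
Product: 3 2-(benzyloxy)-6-hydroxy-4-(methoxymethoxy)benzaldehyde
Conditions: BnBr (1.05 equiv), K2CO3, acetone, rt
Reagents that add atoms: benzyl bromide, BrCc1ccccc1
Why: Williamson etherification; once one ortho-OH is benzylated the other stays chelated to the aldehyde and is not alkylated.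

Step 3
Reactants: 3 2-(benzyloxy)-6-hydroxy-4-(methoxymethoxy)benzaldehyde; 4 1-[4-(benzyloxy)phenyl]ethan-1-one
Product: 5 (E)-3-[2-(benzyloxy)-6-hydroxy-4-(methoxymethoxy)phenyl]-1-[4-(benzyloxy)phenyl]prop-2-en-1-one
Conditions: KOH, EtOH, rt
Reagents that add atoms: none
Why: Claisen–Schmidt aldol condensation with E1cB dehydration gives the E-enone; MOM and benzyl ethers are base-stable.

Step 4
Reactants: 5 (E)-3-[2-(benzyloxy)-6-hydroxy-4-(methoxymethoxy)phenyl]-1-[4-(benzyloxy)phenyl]prop-2-en-1-one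
Product: 7 (1S)-3-[2-(benzyloxy)-6-hydroxy-4-(methoxymethoxy)phenyl]-1-[4-(benzyloxy)phenyl]propan-1-ol, via saturated ketone 6 (not isolated)
Conditions: RuCl[(S,S)-TsDPEN](p-cymene) (2 mol%), HCO2H–Et3N (5:2), DMF, 40 °C
Reagents that add atoms: none
Why: Noyori–Ikariya asymmetric transfer hydrogenation; the ruthenium hydride first saturates the conjugated C=C and then reduces the aryl ketone, the (S,S) ligand giving the S carbinol that becomes the flavan stereocentre.

Step 5
Reactants: 7 (1S)-3-[2-(benzyloxy)-6-hydroxy-4-(methoxymethoxy)phenyl]-1-[4-(benzyloxy)phenyl]propan-1-ol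
Product: 8 (2R)-5-(benzyloxy)-2-[4-(benzyloxy)phenyl]-7-(methoxymethoxy)chromane
Conditions: PPh3, DIAD, THF, 0 °C → rt
Reagents that add atoms: none
Why: Mitsunobu cycloetherification; the ortho phenol displaces the activated benzylic alcohol with inversion, so the S carbinol gives the 2R flavan.

Step 6
Reactants: 8 (2R)-5-(benzyloxy)-2-[4-(benzyloxy)phenyl]-7-(methoxymethoxy)chromane
Product: 9 (2R)-5-(benzyloxy)-2-[4-(benzyloxy)phenyl]chroman-7-ol
Conditions: HCl (cat.), MeOH–THF, 40 °C
Reagents that add atoms: none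
Why: Acid-catalysed acetal exchange removes only the MOM group; benzyl ethers and the chromane ring survive these mild conditions.

Step 7
Reactants: 1 2,4,6-trihydroxybenzaldehyde
Product: 10 2,4-bis(benzyloxy)-6-hydroxybenzaldehyde
Conditions: BnBr (2.1 equiv), K2CO3, DMF, rt
Reagents that add atoms: benzyl bromide, BrCc1ccccc1
Why: Williamson etherification; the ortho-OH chelated to the aldehyde stays free.

Step 8
Reactants: 10 2,4-bis(benzyloxy)-6-hydroxybenzaldehyde
Product: 11 3,5-bis(benzyloxy)-2-(hydroxymethyl)phenol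
Conditions: NaBH4, THF–MeOH, 0 °C; neutral work-up, used at once
Reagents that add atoms: none
Why: Hydride reduction of the aldehyde to the salicyl alcohol.

Step 9
Reactants: 11 3,5-bis(benzyloxy)-2-(hydroxymethyl)phenol
Product: 13 3,5-bis(benzyloxy)-2-(nitromethyl)phenol, via o-quinone methide 12 (not isolated)
Conditions: NaNO2 (5 equiv), DMSO–H2O (9:1), 60 °C; cold pH 6 phosphate buffer work-up
Reagents that add atoms: sodium nitrite, [Na+].[O-]N=O
Why: Proposed new method: the electron-rich salicyl alcohol loses water on warming to give o-quinone methide 12, which nitrite captures at the exocyclic carbon; O-attack gives a nitrite ester that re-ionises, whereas N-attack gives the C-nitro compound, which is drained from the equilibrium as its nitronate, so 13 accumulates; closest known reactions are the 1,4-additions of azide, cyanide and sulfinate to o-quinone methides and the conjugate addition of NaNO2 to enones.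

Step 10
Reactants: 4 1-[4-(benzyloxy)phenyl]ethan-1-one
Product: 14 2-[4-(benzyloxy)phenyl]-2-oxoacetaldehyde
Conditions: SeO2, dioxane–H2O, reflux
Reagents that add atoms: selenium dioxide, O=[Se]=O
Why: Riley oxidation of the methyl ketone to the arylglyoxal.

Step 11
Reactants: 13 3,5-bis(benzyloxy)-2-(nitromethyl)phenol; 14 2-[4-(benzyloxy)phenyl]-2-oxoacetaldehyde
Product: 16 (E)-1-[4-(benzyloxy)phenyl]-3-[2,4-bis(benzyloxy)-6-hydroxyphenyl]-3-nitroprop-2-en-1-one, via nitroaldol 15 (not isolated)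
Conditions: Et3N (10 mol%), THF, 0 °C; then DCC, CuCl (10 mol%), rt
Reagents that add atoms: none
Why: Henry (nitroaldol) addition of the acidic aryl nitromethane to the aldehyde carbon of the glyoxal, then CuCl-catalysed DCC dehydration, the standard route to β-nitroenones; 16 equilibrates with its cyclic 2H-chromen-2-ol hemiketal.

Step 12
Reactants: 9 (2R)-5-(benzyloxy)-2-[4-(benzyloxy)phenyl]chroman-7-ol; 16 (E)-1-[4-(benzyloxy)phenyl]-3-[2,4-bis(benzyloxy)-6-hydroxyphenyl]-3-nitroprop-2-en-1-one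
Product: 18 penta-O-benzyl 4-deoxo-4-nitro analogue of the target (C4 epimers), via keto diphenol adduct 17 (not isolated)
Conditions: quinidine- or quinine-derived 9-epi squaramide 3-{[3,5-bis(trifluoromethyl)phenyl]amino}-4-[(6′-methoxycinchonan-9-yl)amino]cyclobut-3-ene-1,2-dione (10 mol%, the pseudoenantiomer that leads to (2S,3S)-18), CH2Cl2, −20 °C; then CSA (25 mol%), 4 Å MS, 0 °C → rt
Reagents that add atoms: none
Why: Proposed new method: nitroenone 16 is an enolonium (α-cation) equivalent of the future C4 ketone, its C3 being electrophilic because it is β to nitro; the squaramide NH groups bind the nitro group while the quinuclidine nitrogen hydrogen-bonds the 7′-OH of 9, so the ortho carbon C8′ (more accessible than C6′, which is flanked by the benzyl ether) adds to one face of C3 in an asymmetric Friedel–Crafts alkylation that sets the ring-fusion CH as S; CSA then condenses the C2 ketone of 17 with the 7′-OH and the ring A ortho-OH to the bicyclic bis-aryl ketal, whose C2 configuration is dictated by C3 because only the cis ring fusion is geometrically possible, and with C4 still CH–NO2 no flavone or 3-aroylbenzofuran can form by loss of H3; closest known reactions are squaramide- or thiourea-catalysed Friedel–Crafts additions of naphthols and sesamol to nitroalkenes, arene additions to β-nitroenones, and the acid-mediated condensation of arylglyoxals with two phenols to benzofuro-fused ketals.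

Step 13
Reactants: 18 penta-O-benzyl 4-deoxo-4-nitro analogue of the target (C4 epimers)
Product: 20 penta-O-benzyl ether of the target, via sodium nitronate 19 (not isolated)
Conditions: NaOMe (1.1 equiv), MeOH–THF, 0 °C; then aq. TiCl3 (4 equiv), NH4OAc buffer (pH 5–6), 0 °C → rt
Reagents that add atoms: water, O
Why: McMurry TiCl3 Nef reaction; the nitronate is made while no ketone is present, then reduced to the imine and hydrolysed at buffered pH, where the new β-aryloxy ketone does not undergo E1cB ring opening; both C4 epimers converge and C3 cannot epimerise in the cis-fused system.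

Step 14
Reactants: 20 penta-O-benzyl ether of the target
Product: 21 target
Conditions: H2 (1 atm), Pd/C (10 wt%), EtOAc–MeOH, rt
Reagents that add atoms: none
Why: Catalytic hydrogenolysis of the five benzyl aryl ethers under neutral conditions, which avoids the acid- or base-induced opening of the ketal to the aromatic isomers; no stereocentre is touched.

**Compound list**

1 | 2,4,6-trihydroxybenzaldehyde | O=Cc1c(O)cc(O)cc1O | starting material
2 | 2,6-dihydroxy-4-(methoxymethoxy)benzaldehyde | O=Cc1c(O)cc(OCOC)cc1O | intermediate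
3 | 2-(benzyloxy)-6-hydroxy-4-(methoxymethoxy)benzaldehyde | O=Cc1c(O)cc(OCOC)cc1OCc1ccccc1 | intermediate
4 | 1-[4-(benzyloxy)phenyl]ethan-1-one | CC(=O)c1ccc(OCc2ccccc2)cc1 | starting material
5 | (E)-3-[2-(benzyloxy)-6-hydroxy-4-(methoxymethoxy)phenyl]-1-[4-(benzyloxy)phenyl]prop-2-en-1-one | O=C(/C=C/c1c(O)cc(OCOC)cc1OCc1ccccc1)c1ccc(OCc2ccccc2)cc1 | intermediate
6 | 3-[2-(benzyloxy)-6-hydroxy-4-(methoxymethoxy)phenyl]-1-[4-(benzyloxy)phenyl]propan-1-one | O=C(CCc1c(O)cc(OCOC)cc1OCc1ccccc1)c1ccc(OCc2ccccc2)cc1 | intermediate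
7 | (1S)-3-[2-(benzyloxy)-6-hydroxy-4-(methoxymethoxy)phenyl]-1-[4-(benzyloxy)phenyl]propan-1-ol | O[C@@H](CCc1c(O)cc(OCOC)cc1OCc1ccccc1)c1ccc(OCc2ccccc2)cc1 | intermediate
8 | (2R)-5-(benzyloxy)-2-[4-(benzyloxy)phenyl]-7-(methoxymethoxy)chromane | COCOc1cc(OCc2ccccc2)c2c(c1)O[C@@H](c1ccc(OCc3ccccc3)cc1)CC2 | intermediate
9 | (2R)-5-(benzyloxy)-2-[4-(benzyloxy)phenyl]chroman-7-ol | Oc1cc(OCc2ccccc2)c2c(c1)O[C@@H](c1ccc(OCc3ccccc3)cc1)CC2 | intermediate
10 | 2,4-bis(benzyloxy)-6-hydroxybenzaldehyde | O=Cc1c(O)cc(OCc2ccccc2)cc1OCc1ccccc1 | intermediate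
11 | 3,5-bis(benzyloxy)-2-(hydroxymethyl)phenol | OCc1c(O)cc(OCc2ccccc2)cc1OCc1ccccc1 | intermediate
12 | 3,5-bis(benzyloxy)-6-methylidenecyclohexa-2,4-dien-1-one (o-quinone methide) | C=C1C(=O)C=C(OCc2ccccc2)C=C1OCc1ccccc1 | intermediate
13 | 3,5-bis(benzyloxy)-2-(nitromethyl)phenol | O=[N+]([O-])Cc1c(O)cc(OCc2ccccc2)cc1OCc1ccccc1 | intermediate
14 | 2-[4-(benzyloxy)phenyl]-2-oxoacetaldehyde | O=CC(=O)c1ccc(OCc2ccccc2)cc1 | intermediate
15 | 1-[4-(benzyloxy)phenyl]-3-[2,4-bis(benzyloxy)-6-hydroxyphenyl]-2-hydroxy-3-nitropropan-1-one (diastereomers) | O=C(c1ccc(OCc2ccccc2)cc1)C(O)C(c1c(O)cc(OCc2ccccc2)cc1OCc1ccccc1)[N+](=O)[O-] | intermediate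
16 | (E)-1-[4-(benzyloxy)phenyl]-3-[2,4-bis(benzyloxy)-6-hydroxyphenyl]-3-nitroprop-2-en-1-one (in equilibrium with its 2H-chromen-2-ol hemiketal) | O=C(c1ccc(OCc2ccccc2)cc1)/C=C(\c1c(O)cc(OCc2ccccc2)cc1OCc1ccccc1)[N+](=O)[O-] | intermediate
17 | (2S)-1-[4-(benzyloxy)phenyl]-2-{(2R)-5-(benzyloxy)-2-[4-(benzyloxy)phenyl]-7-hydroxychroman-8-yl}-3-[2,4-bis(benzyloxy)-6-hydroxyphenyl]-3-nitropropan-1-one (C3 epimers; hemiketal tautomers) | O=C(c1ccc(OCc2ccccc2)cc1)[C@@H](c1c(O)cc(OCc2ccccc2)c2c1O[C@@H](c1ccc(OCc3ccccc3)cc1)CC2)C(c1c(O)cc(OCc2ccccc2)cc1OCc1ccccc1)[N+](=O)[O-] | intermediate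
18 | (2S,3S)-5,7-bis(benzyloxy)-2-[4-(benzyloxy)phenyl]-4-nitrochromane whose C2 is bonded to O7′ and C3 to C8′ of (2′R)-5′-(benzyloxy)-2′-[4-(benzyloxy)phenyl]chromane (cis-fused ketal; C4 epimers) | O=[N+]([O-])C1c2c(OCc5ccccc5)cc(OCc5ccccc5)cc2O[C@@]2(c3ccc(OCc5ccccc5)cc3)Oc3cc(OCc5ccccc5)c4c(c3[C@@H]12)O[C@@H](c1ccc(OCc5ccccc5)cc1)CC4 | intermediate
19 | sodium nitronate of 18 | [Na+].[O-][N+]([O-])=C1c2c(OCc5ccccc5)cc(OCc5ccccc5)cc2O[C@@]2(c3ccc(OCc5ccccc5)cc3)Oc3cc(OCc5ccccc5)c4c(c3[C@@H]12)O[C@@H](c1ccc(OCc5ccccc5)cc1)CC4 | intermediate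
20 | (2S,3S)-5,7-bis(benzyloxy)-2-[4-(benzyloxy)phenyl]chroman-4-one whose C2 is bonded to O7′ and C3 to C8′ of (2′R)-5′-(benzyloxy)-2′-[4-(benzyloxy)phenyl]chromane (penta-O-benzyl ether of 21) | O=C1c2c(OCc5ccccc5)cc(OCc5ccccc5)cc2O[C@@]2(c3ccc(OCc5ccccc5)cc3)Oc3cc(OCc5ccccc5)c4c(c3[C@@H]12)O[C@@H](c1ccc(OCc5ccccc5)cc1)CC4 | intermediate
21 | (2S,3S)-5,7-dihydroxy-2-(4-hydroxyphenyl)chroman-4-one whose C2 is bonded to O7′ and C3 to C8′ of (2′R)-5′-hydroxy-2′-(4-hydroxyphenyl)chromane (cis-fused ketal) | O=C1c2c(O)cc(O)cc2O[C@@]2(c3ccc(O)cc3)Oc3cc(O)c4c(c3[C@@H]12)O[C@@H](c1ccc(O)cc1)CC4 | target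

**Step count and risks**

Total steps: 14. Longest linear sequence: 9 (steps 1–6, then 12–14).

Step 12 is the most likely to fail. The Friedel–Crafts addition may occur at C6′ instead of C8′, the adduct may lose HNO2 before it is ketalised, or the catalyst may give low induction (the required pseudoenantiomer is assigned by a test reaction). The fallback sets out from 8 and comes back at 18. NBS in CH2Cl2 at −78 °C brominates 8 at the carbon between the MOM ether and the pyran oxygen to give (2R)-5-(benzyloxy)-2-[4-(benzyloxy)phenyl]-8-bromo-7-(methoxymethoxy)chromane F2. Bromine–lithium exchange with n-BuLi, then B(OiPr)3 and aqueous work-up, gives the arylboronic acid F3. A Hayashi-type asymmetric 1,4-addition of F3 to nitroalkene 16, with [RhCl(C2H4)2]2 and (R,R)-2,5-diphenylbicyclo[2.2.2]octa-2,5-diene in dioxane–H2O with KOH, fixes the C8′ regiochemistry and gives the MOM-protected adduct F4. CSA in MeOH–CH2Cl2 then removes the MOM group and closes both ketal rings to 18.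

Step 9 is the second risk: the o-quinone methide may oligomerise or be trapped by the product nitronate. The fallback sets out from 10 and comes back at 13. Condensation of 10 with NH2OH·HCl and NaOAc gives the aldoxime F1, and NaBO3·4H2O in AcOH at 55 °C oxidises the oxime nitrogen to the nitro compound 13, so the C–N bond comes from the aldehyde instead of from nitrite capture.

Step 13 is the third risk: the hindered nitronate may stop at the oxime, or the new β-aryloxy ketone may open. The fallback sets out from 18 and comes back at 20. SnCl2·2H2O, PhSH and Et3N reduce the nitro group to the ketoxime F5, and exchange with glyoxylic acid in aqueous NaOAc buffer–THF transfers the oxime to the aldehyde and releases ketone 20 without a nitronate or a strongly acidic reductant.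

**Further compounds**

F1 | step 9 | (E)-2,4-bis(benzyloxy)-6-hydroxybenzaldehyde oxime | O/N=C/c1c(O)cc(OCc2ccccc2)cc1OCc1ccccc1
F2 | step 12 | (2R)-5-(benzyloxy)-2-[4-(benzyloxy)phenyl]-8-bromo-7-(methoxymethoxy)chromane | COCOc1cc(OCc2ccccc2)c2c(c1Br)O[C@@H](c1ccc(OCc3ccccc3)cc1)CC2
F3 | step 12 | {(2R)-5-(benzyloxy)-2-[4-(benzyloxy)phenyl]-7-(methoxymethoxy)chroman-8-yl}boronic acid | COCOc1cc(OCc2ccccc2)c2c(c1B(O)O)O[C@@H](c1ccc(OCc3ccccc3)cc1)CC2
F4 | step 12 | (2S)-1-[4-(benzyloxy)phenyl]-2-{(2R)-5-(benzyloxy)-2-[4-(benzyloxy)phenyl]-7-(methoxymethoxy)chroman-8-yl}-3-[2,4-bis(benzyloxy)-6-hydroxyphenyl]-3-nitropropan-1-one | O=C(c1ccc(OCc2ccccc2)cc1)[C@@H](c1c(OCOC)cc(OCc2ccccc2)c2c1O[C@@H](c1ccc(OCc3ccccc3)cc1)CC2)C(c1c(O)cc(OCc2ccccc2)cc1OCc1ccccc1)[N+](=O)[O-]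
F5 | step 13 | 4-oxime of 20 | ON=C1c2c(OCc5ccccc5)cc(OCc5ccccc5)cc2O[C@@]2(c3ccc(OCc5ccccc5)cc3)Oc3cc(OCc5ccccc5)c4c(c3[C@@H]12)O[C@@H](c1ccc(OCc5ccccc5)cc1)CC4
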